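Ring numbering: C1 = ring ketone, C2 = amide-bearing carbon, C3 = CH, C4 = carbinol carbon, C5 = CH, C6 = chlorine-bearing carbon; primed numbers belong to the acyl chain.
Cuts, in retrosynthetic order: CO2H back to a silyl-protected CH2OH; the C6–Cl bond and the C5=C6 double bond back to a C5–C6 oxirane; the C4–CH2 bond (alkyllithium plus C4 ketone); the oxirane C–O bonds and the C1 ketal back to an anilide; the amide N–C1' bond; C2'=C3' and C7'=C8' (two carbonyl olefinations).
Enabling feature: in the cyclohexa-2,5-dienone ring, C1(=O)–C6(Cl)=C5H is an alpha-chloroenone, formally a C5–C6 epoxy ketone plus HCl minus water. C4 is stereogenic only because C6 carries Cl while C2 carries N, so an oxirane on C5–C6 can steer the construction of C4 and then be erased.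
Forward order: the acyl chain is built from a five-carbon meso unit extended at both ends and joined to the arene as the anilide. The arene is dearomatised to the carbocycle, the oxirane is fused on at C5–C6, the C4 chain is added, the ketal is removed, the oxirane becomes the chloroalkene, and the chain end is oxidised.
Stereochemistry: the syn 1,3-dimethyl pair comes from enzymatic desymmetrisation of a meso diol, the E-alkene from the phosphonate olefination, the oxirane from a chiral phase-transfer catalyst, and C4 from addition anti to that oxirane.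

Key step: step 15

Assumption: the Pseudomonas fluorescens lipase is taken to acetylate the hydroxymethyl arm on the S-configured carbon of the meso diol, and N-benzylcinchonidinium chloride is taken to deliver the peroxide to the ring face that gives the 5S,6R oxirane, as these catalysts behave with closely related substrates; the pseudoenantiomeric cinchoninium salt would reverse the ring face.

Step 1
Reactants: 1 cis-2,4-dimethylglutaric anhydride (meso)
Product: 2 (2R,4S)-2,4-dimethylpentane-1,5-diol (meso)
Conditions: LiAlH4, THF, 0 °C to reflux; aq NaOH work-up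
Reagents that add atoms: none
Why: Exhaustive hydride reduction of a cyclic anhydride to the 1,5-diol does not touch the two alpha carbons, so the cis (meso) relationship of the methyl groups is carried over.

Step 2
Reactants: 2 (2R,4S)-2,4-dimethylpentane-1,5-diol
Product: 3 (2S,4R)-5-hydroxy-2,4-dimethylpentyl acetate
Conditions: lipase from Pseudomonas fluorescens (Amano AK), vinyl acetate, THF, rt
Reagents that add atoms: vinyl acetate, C=COC(C)=O
Why: Enzymatic desymmetrisation by irreversible transesterification, in which the lipase distinguishes the two enantiotopic hydroxymethyl arms and thereby fixes the absolute configuration of both methyl-bearing carbons at once.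

Step 3
Reactants: 3 (2S,4R)-5-hydroxy-2,4-dimethylpentyl acetate
Product: 4 (2S,4R)-2,4-dimethyl-5-oxopentyl acetate
Conditions: 2,2,6,6-tetramethylpiperidin-1-oxyl (TEMPO, 10 mol%), PhI(OAc)2, CH2Cl2, rt
Reagents that add atoms: none
Why: Nitroxyl-catalysed alcohol oxidation with a trivalent iodine co-oxidant stops at the aldehyde under nearly neutral conditions, so the alpha stereocentre should not epimerise and the acetate stays in place.

Step 4
Reactants: 4 (2S,4R)-2,4-dimethyl-5-oxopentyl acetate; 5 isopropyltriphenylphosphonium iodide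
Product: 7 (2S,4R)-2,4,6-trimethylhept-5-en-1-yl acetate, via isopropylidene(triphenyl)phosphorane 6 (not isolated)
Conditions: 5, n-BuLi, THF, 0 °C; then 4, −78 °C to rt
Reagents that add atoms: none
Why: Wittig olefination with a non-stabilised ylide is far faster at the aldehyde than at the acetate at low temperature, and no alkene geometry arises because the new terminus carries two methyl groups.

Step 5
Reactants: 7 (2S,4R)-2,4,6-trimethylhept-5-en-1-yl acetate
Product: 8 (2S,4R)-2,4,6-trimethylhept-5-en-1-ol
Conditions: K2CO3 (cat.), MeOH, rt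
Reagents that add atoms: none
Why: Base-catalysed methanolysis (transesterification) removes the acetate without affecting the alkene or either stereocentre.

Step 6
Reactants: 8 (2S,4R)-2,4,6-trimethylhept-5-en-1-ol
Product: 9 (2S,4R)-2,4,6-trimethylhept-5-enal
Conditions: 2,2,6,6-tetramethylpiperidin-1-oxyl (TEMPO, 10 mol%), PhI(OAc)2, CH2Cl2, rt
Reagents that add atoms: none
Why: The same nitroxyl-catalysed oxidation tolerates trisubstituted alkenes and gives the alpha-methyl aldehyde without base, which protects the C2 stereocentre.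

Step 7
Reactants: 9 (2S,4R)-2,4,6-trimethylhept-5-enal; 10 triethyl phosphonoacetate
Product: 12 ethyl (2E,4S,6R)-4,6,8-trimethylnona-2,7-dienoate, via sodium phosphonoacetate carbanion 11 (not isolated)
Conditions: 10, NaH, THF, 0 °C; then 9, 0 °C to rt
Reagents that add atoms: none
Why: Horner–Wadsworth–Emmons olefination with a stabilised phosphonate anion should give the E-enoate, and the preformed, weakly basic anion leaves the adjacent methyl-bearing centre untouched.

Step 8
Reactants: 12 ethyl (2E,4S,6R)-4,6,8-trimethylnona-2,7-dienoate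
Product: 13 (2E,4S,6R)-4,6,8-trimethylnona-2,7-dienoic acid
Conditions: LiOH, THF/H2O, rt; then 1 M HCl
Reagents that add atoms: lithium hydroxide, [Li+].[OH-]
Why: Saponification of an ethyl enoate at room temperature is too mild to deprotonate the gamma position, so neither the alkene position nor C4' should change.

Step 9
Reactants: 13 (2E,4S,6R)-4,6,8-trimethylnona-2,7-dienoic acid; 14 2,5-dimethoxyaniline
Product: 16 (2E,4S,6R)-N-(2,5-dimethoxyphenyl)-4,6,8-trimethylnona-2,7-dienamide, via dienoyl chloride 15 (not isolated)
Conditions: 1-chloro-N,N,2-trimethylprop-1-en-1-amine, CH2Cl2, 0 °C; then 14, pyridine, 0 °C to rt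
Reagents that add atoms: none
Why: Amide formation through the acid chloride, which the alpha-chloroenamine generates under neutral conditions without free HCl, so the trisubstituted alkene is not hydrochlorinated and the electron-rich aniline acylates readily.

Step 10
Reactants: 16 (2E,4S,6R)-N-(2,5-dimethoxyphenyl)-4,6,8-trimethylnona-2,7-dienamide
Product: 18 (2E,4S,6R)-N-(6,6-dimethoxy-3-oxocyclohexa-1,4-dien-1-yl)-4,6,8-trimethylnona-2,7-dienamide (quinone monoketal), via quinone imide ketal 17 (not isolated)
Conditions: PhI(OAc)2, MeOH, 0 °C to rt; aq NaHCO3 work-up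
Reagents that add atoms: methanol, CO; water, O
Why: Oxidative dearomatisation of a para-dimethoxy anilide with a trivalent iodine reagent, in which methanol is captured at the methoxy-bearing carbon ortho to nitrogen and the vinylogous imidate left at the other methoxy carbon is hydrolysed on work-up, placing the ketal at C1 and the free ketone at C4.

Step 11
Reactants: 18 quinone monoketal
Product: 19 (2E,4S,6R)-N-[(1R,6S)-2,2-dimethoxy-5-oxo-7-oxabicyclo[4.1.0]hept-3-en-3-yl]-4,6,8-trimethylnona-2,7-dienamide (5S,6R-epoxy quinone monoketal)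
Conditions: t-BuOOH, aq NaOH, N-benzylcinchonidinium chloride (10 mol%), toluene, rt
Reagents that add atoms: tert-butyl hydroperoxide, CC(C)(C)OO
Why: Weitz–Scheffer nucleophilic epoxidation under chiral phase-transfer catalysis, in which the peroxide anion attacks only the unsubstituted C5=C6 enone (C2=C3 is deactivated by the nitrogen donor and both chain alkenes are inert to peroxide anions) while the ion pair with the cinchonidinium cation selects the ring face and so sets C5 (S) and C6 (R).

Step 12
Reactants: 20 (5-bromopentyloxy)(tert-butyl)dimethylsilane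
Product: 21 tert-butyl(5-iodopentyloxy)dimethylsilane
Conditions: NaI, acetone, reflux
Reagents that add atoms: sodium iodide, [Na+].[I-]
Why: Finkelstein halide exchange driven by precipitation of NaBr supplies the primary iodide, the halide class for which exchange with t-BuLi is clean.

Step 13
Reactants: 19 5S,6R-epoxy quinone monoketal; 21 tert-butyl(5-iodopentyloxy)dimethylsilane
Product: 23 (2E,4S,6R)-N-[(1R,5R,6S)-5-{5-[tert-butyl(dimethyl)silyl]oxypentyl}-5-hydroxy-2,2-dimethoxy-7-oxabicyclo[4.1.0]hept-3-en-3-yl]-4,6,8-trimethylnona-2,7-dienamide (4R,5S,6R; hydroxyl syn to the oxirane oxygen), via 5-silyloxypentyllithium 22 (not isolated)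
Conditions: 21 (2.5 equiv), t-BuLi (5.0 equiv), Et2O/pentane, −78 °C; then 19 in THF, −78 °C; AcOH quench at −78 °C
Reagents that add atoms: none
Why: Lithium–iodine exchange followed by 1,2-addition to the C4 ketone, in which the first equivalent of alkyllithium removes the amide proton (which also shields the acrylamide from conjugate attack) and the second approaches the carbonyl from the face opposite the oxirane oxygen for steric and electrostatic reasons, setting C4 as R.

Step 14
Reactants: 23 syn-hydroxy epoxy ketal
Product: 24 (2E,4S,6R)-N-[(1R,5R,6S)-5-{5-[tert-butyl(dimethyl)silyl]oxypentyl}-5-hydroxy-2-oxo-7-oxabicyclo[4.1.0]hept-3-en-3-yl]-4,6,8-trimethylnona-2,7-dienamide (4R,5S,6R-epoxyquinol)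
Conditions: pyridinium p-toluenesulfonate (cat.), acetone/H2O 10:1, rt
Reagents that add atoms: water, O
Why: Mild acid-catalysed ketal hydrolysis unmasks the C1 ketone with an acid too weak to open the oxirane, ionise the tertiary allylic alcohol or cleave the primary silyl ether at a useful rate.

Step 15
Reactants: 24 4R,5S,6R-epoxyquinol
Product: 26 (2E,4S,6R)-N-[(3R)-3-{5-[tert-butyl(dimethyl)silyl]oxypentyl}-5-chloro-3-hydroxy-6-oxocyclohexa-1,4-dien-1-yl]-4,6,8-trimethylnona-2,7-dienamide, via trans chlorohydrin 25 (not isolated)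
Conditions: pyridinium chloride (3 equiv), MeCN, 0 °C to rt
Reagents that add atoms: pyridinium chloride, [Cl-].c1cc[nH+]cc1
Why: The pyridinium ion activates the oxirane oxygen and chloride displaces it at C6 in an SN2 sense to give the trans 6-chloro-5-hydroxy ketone 25, whose C6–H, acidified by the C1 carbonyl and by chlorine, is removed by the liberated pyridine so that the C5 hydroxyl leaves by an E1cB pathway and the C5=C6(Cl) bond appears. The closest known reaction type is the hydrogen chloride opening of cyclic alpha,beta-epoxy ketones with spontaneous dehydration to 2-chloro-2-enones. No ring is closed; the three-membered ring is consumed and the carbocycle is left as it is. No lasting stereocentre is created, since the two centres of 25 follow from anti opening and are both flattened, while C4 has no hydrogen to lose, is not ionised under buffered conditions and keeps its R configuration. The selectivity needed is chloride attack at C6 instead of C5, which is secured by the carbonyl-accelerated displacement at the alpha carbon and by the neopentyl-like shielding of C5 by the fully substituted C4. The weak acid should also spare the trisubstituted chain alkene, the primary silyl ether and the rearrangement-prone quinol.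

Step 16
Reactants: 26 chloroquinol silyl ether
Product: 27 (2E,4S,6R)-N-[(3R)-5-chloro-3-hydroxy-3-(5-hydroxypentyl)-6-oxocyclohexa-1,4-dien-1-yl]-4,6,8-trimethylnona-2,7-dienamide
Conditions: HF·pyridine, pyridine/THF, 0 °C
Reagents that add atoms: none
Why: Fluoride-mediated cleavage of a primary silyl ether under buffered, weakly acidic conditions avoids the basic fluoride sources that could attack the chloro dienone.

Step 17
Reactants: 27 chloroquinol primary alcohol
Product: 29 5-[(1R)-3-chloro-1-hydroxy-4-oxo-5-{[(2E,4S,6R)-4,6,8-trimethylnona-2,7-dienoyl]amino}cyclohexa-2,5-dien-1-yl]pentanoic acid (target), via chain aldehyde 28 (not isolated)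
Conditions: 2,2,6,6-tetramethylpiperidin-1-oxyl (TEMPO, 20 mol%), PhI(OAc)2 (2.5 equiv), MeCN/H2O 1:1, rt
Reagents that add atoms: water, O
Why: Nitroxyl-catalysed oxidation in aqueous medium takes the primary alcohol through aldehyde 28 and its hydrate to the acid, while the tertiary carbinol cannot be oxidised, a seven-membered lactol is not favoured and the alkenes tolerate this oxidant system.

Compound list
1 | cis-2,4-dimethylglutaric anhydride, (3R,5S)-3,5-dimethyloxane-2,6-dione (meso) | O=C1[C@H](C)C[C@H](C)C(=O)O1 | starting material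
2 | (2R,4S)-2,4-dimethylpentane-1,5-diol (meso) | OC[C@H](C)C[C@H](C)CO | intermediate
3 | (2S,4R)-5-hydroxy-2,4-dimethylpentyl acetate | OC[C@H](C)C[C@H](C)COC(C)=O | intermediate
4 | (2S,4R)-2,4-dimethyl-5-oxopentyl acetate | O=C[C@H](C)C[C@H](C)COC(C)=O | intermediate
5 | isopropyltriphenylphosphonium iodide | CC(C)[P+](c1ccccc1)(c1ccccc1)c1ccccc1.[I-] | starting material
6 | isopropylidene(triphenyl)phosphorane | CC(C)=P(c1ccccc1)(c1ccccc1)c1ccccc1 | intermediate
7 | (2S,4R)-2,4,6-trimethylhept-5-en-1-yl acetate | CC(C)=C[C@H](C)C[C@H](C)COC(C)=O | intermediate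
8 | (2S,4R)-2,4,6-trimethylhept-5-en-1-ol | CC(C)=C[C@H](C)C[C@H](C)CO | intermediate
9 | (2S,4R)-2,4,6-trimethylhept-5-enal | CC(C)=C[C@H](C)C[C@H](C)C=O | intermediate
10 | triethyl phosphonoacetate | CCOC(=O)CP(=O)(OCC)OCC | starting material
11 | sodium salt of triethyl phosphonoacetate (carbanion) | [Na+].CCOC(=O)[CH-]P(=O)(OCC)OCC | intermediate
12 | ethyl (2E,4S,6R)-4,6,8-trimethylnona-2,7-dienoate | CC(C)=C[C@H](C)C[C@H](C)/C=C/C(=O)OCC | intermediate
13 | (2E,4S,6R)-4,6,8-trimethylnona-2,7-dienoic acid | CC(C)=C[C@H](C)C[C@H](C)/C=C/C(=O)O | intermediate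
14 | 2,5-dimethoxyaniline | COc1ccc(OC)c(N)c1 | starting material
15 | (2E,4S,6R)-4,6,8-trimethylnona-2,7-dienoyl chloride | CC(C)=C[C@H](C)C[C@H](C)/C=C/C(=O)Cl | intermediate
16 | (2E,4S,6R)-N-(2,5-dimethoxyphenyl)-4,6,8-trimethylnona-2,7-dienamide | CC(C)=C[C@H](C)C[C@H](C)/C=C/C(=O)Nc1cc(OC)ccc1OC | intermediate
17 | (2E,4S,6R)-4,6,8-trimethyl-N-(3,6,6-trimethoxycyclohexa-2,4-dien-1-ylidene)nona-2,7-dienamide (quinone imide ketal) | CC(C)=C[C@H](C)C[C@H](C)/C=C/C(=O)N=C1C=C(OC)C=CC1(OC)OC | intermediate
18 | (2E,4S,6R)-N-(6,6-dimethoxy-3-oxocyclohexa-1,4-dien-1-yl)-4,6,8-trimethylnona-2,7-dienamide (quinone monoketal) | CC(C)=C[C@H](C)C[C@H](C)/C=C/C(=O)NC1=CC(=O)C=CC1(OC)OC | intermediate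
19 | (2E,4S,6R)-N-[(1R,6S)-2,2-dimethoxy-5-oxo-7-oxabicyclo[4.1.0]hept-3-en-3-yl]-4,6,8-trimethylnona-2,7-dienamide (5S,6R-epoxide) | CC(C)=C[C@H](C)C[C@H](C)/C=C/C(=O)NC1=CC(=O)[C@H]2O[C@H]2C1(OC)OC | intermediate
20 | (5-bromopentyloxy)(tert-butyl)dimethylsilane | CC(C)(C)[Si](C)(C)OCCCCCBr | starting material
21 | tert-butyl(5-iodopentyloxy)dimethylsilane | CC(C)(C)[Si](C)(C)OCCCCCI | intermediate
22 | 5-[tert-butyl(dimethyl)silyl]oxypentyllithium | [Li]CCCCCO[Si](C)(C)C(C)(C)C | intermediate
23 | (2E,4S,6R)-N-[(1R,5R,6S)-5-{5-[tert-butyl(dimethyl)silyl]oxypentyl}-5-hydroxy-2,2-dimethoxy-7-oxabicyclo[4.1.0]hept-3-en-3-yl]-4,6,8-trimethylnona-2,7-dienamide (hydroxyl syn to oxirane) | CC(C)=C[C@H](C)C[C@H](C)/C=C/C(=O)NC1=C[C@](O)(CCCCCO[Si](C)(C)C(C)(C)C)[C@H]2O[C@H]2C1(OC)OC | intermediate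
24 | (2E,4S,6R)-N-[(1R,5R,6S)-5-{5-[tert-butyl(dimethyl)silyl]oxypentyl}-5-hydroxy-2-oxo-7-oxabicyclo[4.1.0]hept-3-en-3-yl]-4,6,8-trimethylnona-2,7-dienamide (epoxyquinol) | CC(C)=C[C@H](C)C[C@H](C)/C=C/C(=O)NC1=C[C@](O)(CCCCCO[Si](C)(C)C(C)(C)C)[C@H]2O[C@H]2C1=O | intermediate
25 | (2E,4S,6R)-N-[(3R,4R,5S)-3-{5-[tert-butyl(dimethyl)silyl]oxypentyl}-5-chloro-3,4-dihydroxy-6-oxocyclohex-1-en-1-yl]-4,6,8-trimethylnona-2,7-dienamide (trans chlorohydrin) | CC(C)=C[C@H](C)C[C@H](C)/C=C/C(=O)NC1=C[C@](O)(CCCCCO[Si](C)(C)C(C)(C)C)[C@@H](O)[C@H](Cl)C1=O | intermediate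
26 | (2E,4S,6R)-N-[(3R)-3-{5-[tert-butyl(dimethyl)silyl]oxypentyl}-5-chloro-3-hydroxy-6-oxocyclohexa-1,4-dien-1-yl]-4,6,8-trimethylnona-2,7-dienamide | CC(C)=C[C@H](C)C[C@H](C)/C=C/C(=O)NC1=C[C@](O)(CCCCCO[Si](C)(C)C(C)(C)C)C=C(Cl)C1=O | intermediate
27 | (2E,4S,6R)-N-[(3R)-5-chloro-3-hydroxy-3-(5-hydroxypentyl)-6-oxocyclohexa-1,4-dien-1-yl]-4,6,8-trimethylnona-2,7-dienamide | CC(C)=C[C@H](C)C[C@H](C)/C=C/C(=O)NC1=C[C@](O)(CCCCCO)C=C(Cl)C1=O | intermediate
28 | (2E,4S,6R)-N-[(3R)-5-chloro-3-hydroxy-6-oxo-3-(5-oxopentyl)cyclohexa-1,4-dien-1-yl]-4,6,8-trimethylnona-2,7-dienamide | CC(C)=C[C@H](C)C[C@H](C)/C=C/C(=O)NC1=C[C@](O)(CCCCC=O)C=C(Cl)C1=O | intermediate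
29 | 5-[(1R)-3-chloro-1-hydroxy-4-oxo-5-{[(2E,4S,6R)-4,6,8-trimethylnona-2,7-dienoyl]amino}cyclohexa-2,5-dien-1-yl]pentanoic acid | CC(C)=C[C@H](C)C[C@H](C)/C=C/C(=O)NC1=C[C@](O)(CCCCC(=O)O)C=C(Cl)C1=O | target

Total step count: 17. Longest linear sequence: 16 steps (steps 1–11 and 13–17, from 1 to 29); step 12 is a one-step side branch.

Steps most likely to fail

Step 11. The chiral ammonium salt may discriminate the two ring faces insufficiently. Turnover may be slow because the acidic N–H is deprotonated under the basic two-phase conditions. The two epoxide diastereomers differ only in remote centres and may resist separation. The fallback sets out from 14 and comes back to the route at 19. It moves the epoxidation to a small crystalline carbamate and attaches the chain afterwards.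
- Aniline 14 is treated with allyl chloroformate and pyridine to give allyl N-(2,5-dimethoxyphenyl)carbamate F1.
- PhI(OAc)2 in methanol converts it, through the carbamate quinone imide ketal F2, to the carbamate quinone monoketal F3.
- The phase-transfer epoxidation then gives the carbamate epoxy ketone F4. This is now a mixture of enantiomers only, which can be brought to optical purity by recrystallisation.
- The zerovalent palladium complex Pd(PPh3)4 with morpholine removes the allyl carbamate under neutral conditions to give the free amino epoxy enone F5.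
- N-acylation of its lithium salt (LiOt-Bu, THF) with acid chloride 15, made from 13 as in step 9, gives 19.

Step 13. The N-lithiated substrate may react sluggishly at its deactivated carbonyl. The strongly basic alkyllithium may attack the oxirane or decompose the substrate, and facial selectivity may erode if the temperature has to be raised. The fallback sets out from 20 and 19 and comes back at 23. It changes the nucleophile class and the way it is made.
- Direct magnesium insertion into bromide 20 (Mg, THF) gives 5-silyloxypentylmagnesium bromide F6.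
- F6 is transmetallated with anhydrous CeCl3 at −78 °C to the alkylcerium dichloride F7.
- This far less basic and strongly oxophilic reagent, again used in excess to absorb the amide proton, should add to the C4 ketone of 19 from the face anti to the oxirane and give 23. Step 12 is then not needed.

Step 15. Chloride may attack the wrong oxirane carbon. The sequence may stall at the chlorohydrin stage because dehydration is slow with so weak an acid–base pair. Forcing the conditions may bring on premature desilylation or acid-induced rearrangement of the quinol. The fallback sets out from 24 and comes back at 26. It separates opening and elimination and replaces the dehydration by a base-induced sulfonate elimination.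
- Li2CuCl4 in THF opens the oxirane without a proton acid, and chlorohydrin 25 is now isolated.
- Methanesulfonyl chloride and Et3N at −20 °C sulfonylate only the secondary C5 hydroxyl to give the C5 mesylate F8.
- Excess Et3N (or DBU) then expels mesylate from the C6 enolate to give 26.

Further compounds
F1 | step 11 | allyl N-(2,5-dimethoxyphenyl)carbamate | C=CCOC(=O)Nc1cc(OC)ccc1OC
F2 | step 11 | allyl N-(3,6,6-trimethoxycyclohexa-2,4-dien-1-ylidene)carbamate | C=CCOC(=O)N=C1C=C(OC)C=CC1(OC)OC
F3 | step 11 | allyl N-(6,6-dimethoxy-3-oxocyclohexa-1,4-dien-1-yl)carbamate | C=CCOC(=O)NC1=CC(=O)C=CC1(OC)OC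
F4 | step 11 | allyl N-[(1R,6S)-2,2-dimethoxy-5-oxo-7-oxabicyclo[4.1.0]hept-3-en-3-yl]carbamate | C=CCOC(=O)NC1=CC(=O)[C@H]2O[C@H]2C1(OC)OC
F5 | step 11 | (1S,6R)-4-amino-5,5-dimethoxy-7-oxabicyclo[4.1.0]hept-3-en-2-one | NC1=CC(=O)[C@H]2O[C@H]2C1(OC)OC
F6 | step 13 | 5-[tert-butyl(dimethyl)silyl]oxypentylmagnesium bromide | CC(C)(C)[Si](C)(C)OCCCCC[Mg]Br
F7 | step 13 | dichloro{5-[tert-butyl(dimethyl)silyl]oxypentyl}cerium | CC(C)(C)[Si](C)(C)OCCCCC[Ce](Cl)Cl
F8 | step 15 | C5 methanesulfonate of chlorohydrin 25 | CC(C)=C[C@H](C)C[C@H](C)/C=C/C(=O)NC1=C[C@](O)(CCCCCO[Si](C)(C)C(C)(C)C)[C@@H](OS(C)(=O)=O)[C@H](Cl)C1=O
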